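**Plan**
- Retrosynthesis: the two aryl silyl ethers are removed first; then the C2–C1' bond between ring C and ring B is cut, giving an 8-prenyl-7-silyloxychromone (rings A and C) and a 4-silyloxy-3,5-diprenylphenylboronic acid (ring B); the three aryl–prenyl bonds are cut last.
- Forward, ring B half: 2,6-dibromophenol is silylated, prenylated twice by linear-selective Negishi coupling and borylated at the para C–H bond.
- Forward, rings A and C half: 7-hydroxychromone is converted to its 1,1-dimethylpropargyl ether, semihydrogenated, rearranged (aromatic Claisen) to put the prenyl group on C8, and silylated.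
- The halves are joined by rhodium-catalysed asymmetric 1,4-addition of the arylboronic acid to the chromone; the only stereocentre (C2, S) is set there by the chiral bisphosphine, and buffered fluoride then frees both phenols without opening ring C.
- Enabling features: C2 is the unsubstituted β-carbon of the C2=C3–C4=O vinylogous ester of ring C, so aryl transfer to C2 makes the bond and the stereocentre together; ring B is symmetric, and C1' (para to oxygen) is its only carbon without an ortho substituent, so boron goes there by sterically controlled C–H borylation.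

Key step: step 8

Assumption: the sense of induction of the rhodium/biaryl bisphosphine catalyst on the chromone is taken to follow that on cyclic enones, where the (S)-ligand gives the (S)-adduct (the same face corresponds to 2S in the flavanone); if a test run shows the opposite sense, the (R)-ligand is used instead.

**Step 1**
Reactants: 1 2,6-dibromophenol
Product: 2 tert-butyl(2,6-dibromophenoxy)dimethylsilane
Conditions: TBSCl, imidazole, DMF, rt
Reagents that add atoms: tert-butyldimethylsilyl chloride, CC(C)(C)[Si](C)(C)Cl
Why: Imidazole-promoted silylation of the acidic phenol gives an aryl silyl ether that carries no acidic proton and should tolerate the organozinc reagent, the iridium catalyst and the rhodium step.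

**Step 2**
Reactants: 2 tert-butyl(2,6-dibromophenoxy)dimethylsilane
Product: 3 tert-butyl[2,6-bis(3-methylbut-2-en-1-yl)phenoxy]dimethylsilane
Conditions: prenylZnBr·LiCl (from prenyl bromide, Zn dust, LiCl, THF, 0 °C; 3 equiv), Pd(OAc)2 (cat.), CPhos (2-dicyclohexylphosphino-2',6'-bis(dimethylamino)biphenyl), THF, rt
Reagents that add atoms: prenylzinc bromide, CC(C)=CC[Zn]Br
Why: Linear-selective Negishi cross-coupling at both C–Br bonds: transmetalation gives the sigma-prenyl palladium bound through the CH2 terminus, and the bulky dialkylbiarylphosphine should make direct reductive elimination faster than allyl transposition, so the normal prenyl group and not the 1,1-dimethylallyl isomer is installed twice.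

**Step 3**
Reactants: 3 tert-butyl[2,6-bis(3-methylbut-2-en-1-yl)phenoxy]dimethylsilane
Product: 5 [4-(tert-butyldimethylsilyloxy)-3,5-bis(3-methylbut-2-en-1-yl)phenyl]boronic acid, via aryl pinacol boronate 4 (not isolated)
Conditions: [Ir(OMe)(cod)]2 (cat.), dtbpy (4,4'-di-tert-butyl-2,2'-bipyridine), B2pin2, THF, 60 °C; then NaIO4, NH4OAc, acetone/H2O, rt
Reagents that add atoms: bis(pinacolato)diboron, CC1(C)OB(OC1(C)C)B1OC(C)(C)C(C)(C)O1; water, O
Why: Iridium-catalysed aromatic C–H borylation is sterically controlled and should attack only the C–H bond with no ortho substituent, here the one para to the silyloxy group, and periodate cleavage of the pinacol unit in the same flask then gives the free boronic acid needed for fast transmetalation in step 8.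

**Step 4**
Reactants: 6 7-hydroxy-4H-chromen-4-one
Product: 7 7-[(2-methylbut-3-yn-2-yl)oxy]-4H-chromen-4-one
Conditions: 3-chloro-3-methylbut-1-yne, K2CO3, KI, CuI (cat.), acetone, 55 °C
Reagents that add atoms: 3-chloro-3-methylbut-1-yne, C#CC(C)(C)Cl
Why: Williamson-type O-alkylation of the only acidic site, the 7-phenoxide, by the tertiary propargylic chloride (assisted by iodide and copper) should give the 1,1-dimethylpropargyl aryl ether well below the temperature at which it would cyclise to a chromene.

**Step 5**
Reactants: 7 7-[(2-methylbut-3-yn-2-yl)oxy]-4H-chromen-4-one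
Product: 8 7-[(2-methylbut-3-en-2-yl)oxy]-4H-chromen-4-one
Conditions: H2 (1 atm), Pd/CaCO3 poisoned with Pb(OAc)2 (Lindlar catalyst), quinoline, EtOAc, rt
Reagents that add atoms: none
Why: Lindlar semihydrogenation should stop at the terminal alkene on the poisoned palladium surface and leave the conjugated C2=C3 bond of the chromone untouched.

**Step 6**
Reactants: 8 7-[(2-methylbut-3-en-2-yl)oxy]-4H-chromen-4-one
Product: 10 7-hydroxy-8-(3-methylbut-2-en-1-yl)-4H-chromen-4-one, via ortho-dienone 9 (not isolated)
Conditions: PhNEt2, 130 °C
Reagents that add atoms: none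
Why: Aromatic Claisen rearrangement ([3,3]-sigmatropic shift) of the 1,1-dimethylallyl ether inverts the allyl unit to the normal prenyl group and should go to C8 in preference to C6 because the C7–C8 bond of the benzopyranone has the higher double-bond character (as in the umbelliferone to osthenol case), after which the dienone enolises.

**Step 7**
Reactants: 10 7-hydroxy-8-(3-methylbut-2-en-1-yl)-4H-chromen-4-one
Product: 11 8-(3-methylbut-2-en-1-yl)-7-(triisopropylsilyloxy)-4H-chromen-4-one
Conditions: TIPSCl, imidazole, DMF, rt
Reagents that add atoms: triisopropylsilyl chloride, CC(C)[Si](Cl)(C(C)C)C(C)C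
Why: Imidazole-promoted silylation masks the acidic 7-hydroxyl, and the bulkier triisopropylsilyl group is chosen because this aryl silyl ether lies para to the C4 carbonyl and must survive the aqueous key step.

**Step 8**
Reactants: 5 [4-(tert-butyldimethylsilyloxy)-3,5-bis(3-methylbut-2-en-1-yl)phenyl]boronic acid (2 equiv); 11 8-(3-methylbut-2-en-1-yl)-7-(triisopropylsilyloxy)-4H-chromen-4-one
Product: 12 (2S)-2-[4-(tert-butyldimethylsilyloxy)-3,5-bis(3-methylbut-2-en-1-yl)phenyl]-8-(3-methylbut-2-en-1-yl)-7-(triisopropylsilyloxy)-2,3-dihydro-4H-chromen-4-one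
Conditions: [Rh(OH)(cod)]2 (cat.), (S)-MeO-F12-BIPHEP ((S)-2,2'-bis[bis(3,4,5-trifluorophenyl)phosphino]-6,6'-dimethoxy-1,1'-biphenyl), CH2Cl2/H2O, rt
Reagents that add atoms: none
Why: The hydroxo complex of monovalent rhodium takes the aryl group from boron by transmetalation, the aryl–rhodium species binds and inserts the C2=C3 bond of the chromone so that the aryl carbon bonds to C2 (the β-carbon of the C4 carbonyl) and an oxa-π-allyl rhodium enolate results, and water protonates this at C3 and returns Rh–OH. The closest known reaction type is the Hayashi–Miyaura asymmetric 1,4-addition of arylboronic acids to chromones with electron-poor atropisomeric bisphosphine ligands, which gives flavanones directly. No ring is closed, since ring C is already in place and only changes from chromone to chromanone. The new stereocentre C2 is set under catalyst control: the (S)-bisphosphine shields one face of the bound C2=C3 bond so that the aryl group is delivered to the face that gives 2S. The step needs 1,4- over 1,2-addition and no opening of ring C, which the weakly electrophilic vinylogous-ester carbonyl and the base-free hydroxo-rhodium conditions at room temperature should secure; the trisubstituted prenyl alkenes should not insert into the aryl–rhodium bond, and the boronic acid has no ortho substituent, so transmetalation should outrun protodeboronation.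

**Step 9**
Reactants: 12 (2S)-2-[4-(tert-butyldimethylsilyloxy)-3,5-bis(3-methylbut-2-en-1-yl)phenyl]-8-(3-methylbut-2-en-1-yl)-7-(triisopropylsilyloxy)-2,3-dihydro-4H-chromen-4-one
Product: 13 sophoranone, (2S)-7-hydroxy-2-[4-hydroxy-3,5-bis(3-methylbut-2-en-1-yl)phenyl]-8-(3-methylbut-2-en-1-yl)-2,3-dihydro-4H-chromen-4-one
Conditions: Bu4NF, AcOH (1:1), THF, 0 °C to rt
Reagents that add atoms: none
Why: Fluoride cleaves both aryl silyl ethers through Si–F bond formation, and the acetic acid buffer should keep the 4'-phenol protonated so that ring C is not opened by retro-oxa-Michael reaction (quinone methide pathway) and C2 keeps its configuration, while the prenyl groups are inert to this weak acid.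

**Compound list**
1 | 2,6-dibromophenol | Oc1c(Br)cccc1Br | starting material
2 | tert-butyl(2,6-dibromophenoxy)dimethylsilane | CC(C)(C)[Si](C)(C)Oc1c(Br)cccc1Br | intermediate
3 | tert-butyl[2,6-bis(3-methylbut-2-en-1-yl)phenoxy]dimethylsilane | CC(C)=CCc1cccc(CC=C(C)C)c1O[Si](C)(C)C(C)(C)C | intermediate
4 | 2-[4-(tert-butyldimethylsilyloxy)-3,5-bis(3-methylbut-2-en-1-yl)phenyl]-4,4,5,5-tetramethyl-1,3,2-dioxaborolane (not isolated) | CC(C)=CCc1cc(B2OC(C)(C)C(C)(C)O2)cc(CC=C(C)C)c1O[Si](C)(C)C(C)(C)C | intermediate
5 | [4-(tert-butyldimethylsilyloxy)-3,5-bis(3-methylbut-2-en-1-yl)phenyl]boronic acid | CC(C)=CCc1cc(B(O)O)cc(CC=C(C)C)c1O[Si](C)(C)C(C)(C)C | intermediate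
6 | 7-hydroxy-4H-chromen-4-one (7-hydroxychromone) | O=c1ccoc2cc(O)ccc12 | starting material
7 | 7-[(2-methylbut-3-yn-2-yl)oxy]-4H-chromen-4-one | C#CC(C)(C)Oc1ccc2c(c1)occc2=O | intermediate
8 | 7-[(2-methylbut-3-en-2-yl)oxy]-4H-chromen-4-one | C=CC(C)(C)Oc1ccc2c(c1)occc2=O | intermediate
9 | 8-(3-methylbut-2-en-1-yl)-8H-chromene-4,7-dione (ortho-dienone, racemic, not isolated) | O=C1C=CC2=C(OC=CC2=O)C1CC=C(C)C | intermediate
10 | 7-hydroxy-8-(3-methylbut-2-en-1-yl)-4H-chromen-4-one | CC(C)=CCc1c(O)ccc2c1occc2=O | intermediate
11 | 8-(3-methylbut-2-en-1-yl)-7-(triisopropylsilyloxy)-4H-chromen-4-one | CC(C)=CCc1c(O[Si](C(C)C)(C(C)C)C(C)C)ccc2c1occc2=O | intermediate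
12 | (2S)-2-[4-(tert-butyldimethylsilyloxy)-3,5-bis(3-methylbut-2-en-1-yl)phenyl]-8-(3-methylbut-2-en-1-yl)-7-(triisopropylsilyloxy)-2,3-dihydro-4H-chromen-4-one | CC(C)=CCc1cc([C@@H]2CC(=O)c3ccc(O[Si](C(C)C)(C(C)C)C(C)C)c(CC=C(C)C)c3O2)cc(CC=C(C)C)c1O[Si](C)(C)C(C)(C)C | intermediate
13 | sophoranone, (2S)-7-hydroxy-2-[4-hydroxy-3,5-bis(3-methylbut-2-en-1-yl)phenyl]-8-(3-methylbut-2-en-1-yl)-2,3-dihydro-4H-chromen-4-one | CC(C)=CCc1cc([C@@H]2CC(=O)c3ccc(O)c(CC=C(C)C)c3O2)cc(CC=C(C)C)c1O | target

**Step count**
Total steps: 9 (ring B half: steps 1 to 3; rings A and C half: steps 4 to 7; union and deprotection: steps 8 and 9).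
Longest linear sequence: 6 steps (6 to 13 through steps 4, 5, 6, 7, 8 and 9).

**Steps most likely to fail**

Step 8. Insertion of the electron-rich 7-silyloxychromone may be slow, so that protodeboronation of 5 competes. A second aryl transfer to the C4 carbonyl of the product, opening of ring C, or insufficient facial selectivity would lower yield or enantiopurity. The fallback gives up catalyst control of the stereocentre and uses resolution. It sets out from 5 and 11: addition under achiral cationic divalent palladium catalysis (Pd(OCOCF3)2, 2,2'-bipyridine, NH4PF6, H2O, ClCH2CH2Cl, 60 °C) should give racemic 2-[4-(tert-butyldimethylsilyloxy)-3,5-bis(3-methylbut-2-en-1-yl)phenyl]-8-(3-methylbut-2-en-1-yl)-7-(triisopropylsilyloxy)-2,3-dihydro-4H-chromen-4-one F1. Its enantiomers are separated by preparative chromatography on a chiral stationary phase (amylose tris(3,5-dimethylphenylcarbamate)), and the (2S)-enantiomer is compound 12, where the route is rejoined.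

Step 2. The second coupling next to the bulky silyloxy group may stall, the allyl unit may transpose to the 1,1-dimethylallyl isomer, or a C–Br bond may be reduced. The fallback installs a symmetric allyl group first and makes the trisubstituted alkene afterwards. It sets out from 2: Stille coupling with allyltributylstannane (Pd(PPh3)4, toluene, 100 °C) should give tert-butyl[2,6-di(prop-2-en-1-yl)phenoxy]dimethylsilane F2. Cross-metathesis of F2 with 2-methylbut-2-ene (second-generation Grubbs catalyst, RuCl2(=CHPh)(PCy3)(H2IMes), CH2Cl2, 40 °C) should give compound 3, where the route is rejoined.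

Step 3. The pinacolborane formed may hydroborate or isomerise the prenyl alkenes, a vinylic C–H bond may be borylated, or the silyl ether may be lost during the periodate stage. The fallback changes the order so that no alkene meets the iridium catalyst. It sets out from 2: C–H borylation ([Ir(OMe)(cod)]2, dtbpy, B2pin2, THF, 60 °C) should give tert-butyl[2,6-dibromo-4-(4,4,5,5-tetramethyl-1,3,2-dioxaborolan-2-yl)phenoxy]dimethylsilane F3. Double Negishi prenylation of F3 under the conditions of step 2 (pinacol boronates are inert to organozinc reagents without base) should give compound 4, now isolated, and cleavage with NaIO4 and NH4OAc in acetone/H2O gives compound 5, where the route is rejoined.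

**Further compounds**
F1 | step 8 | racemic 2-[4-(tert-butyldimethylsilyloxy)-3,5-bis(3-methylbut-2-en-1-yl)phenyl]-8-(3-methylbut-2-en-1-yl)-7-(triisopropylsilyloxy)-2,3-dihydro-4H-chromen-4-one | CC(C)=CCc1cc(C2CC(=O)c3ccc(O[Si](C(C)C)(C(C)C)C(C)C)c(CC=C(C)C)c3O2)cc(CC=C(C)C)c1O[Si](C)(C)C(C)(C)C
F2 | step 2 | tert-butyl[2,6-di(prop-2-en-1-yl)phenoxy]dimethylsilane | C=CCc1cccc(CC=C)c1O[Si](C)(C)C(C)(C)C
F3 | step 3 | tert-butyl[2,6-dibromo-4-(4,4,5,5-tetramethyl-1,3,2-dioxaborolan-2-yl)phenoxy]dimethylsilane | CC(C)(C)[Si](C)(C)Oc1c(Br)cc(B2OC(C)(C)C(C)(C)O2)cc1Br
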